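**Strategy.** The synthesis rests on disconnecting ring A (C1, C2, C3, C4, C5, C10; eudesmane numbering) at C2–C3 and C4–C5. The 1,4-relationship between the C1 oxygen and the C4 formyl carbon (C15), with the methyl-bearing C10 next to C1, is the retron of a Diels–Alder reaction. One catalytic, enantioselective cycloaddition of an acyclic 2-methyl-3-silyloxybutadiene with 2,2,2-trifluoroethyl acrylate closes ring A, places both functional carbons and fixes C4. This stereocentre is then relayed to C5 and C10 by conjugate addition–alkylation; ring B (C5–C10) follows by aldol condensation, and C6, C7 and C8 are set on the rigid trans-decalin.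

Key step: step 2

Remark: eudesmane numbering and α/β descriptors (C10 methyl = β) are used for all bicyclic compounds; the target is taken in the open hydroxy aldehyde/hydroxy acid form drawn, which may equilibrate with its C6–O–C15 hemiacetal.

**Step 1**
Reactants: 1 3-methylbut-3-en-2-one
Product: 2 2-methyl-3-[tri(propan-2-yl)silyloxy]buta-1,3-diene
Conditions: TIPSOTf, Et3N, CH2Cl2, 0 °C
Reagents that add atoms: triisopropylsilyl trifluoromethanesulfonate, CC(C)[Si](C(C)C)(C(C)C)OS(=O)(=O)C(F)(F)F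
Why: Soft enolisation and O-silylation (silyl enol ether formation) of the only enolisable position, the acetyl methyl group, should give the 2-silyloxydiene; no stereocentre is formed.

**Step 2**
Reactants: 2 2-methyl-3-[tri(propan-2-yl)silyloxy]buta-1,3-diene; 3 2,2,2-trifluoroethyl prop-2-enoate
Product: 4 2,2,2-trifluoroethyl (1R)-3-methyl-4-[tri(propan-2-yl)silyloxy]cyclohex-3-ene-1-carboxylate
Conditions: chiral B-(o-tolyl)oxazaborolidine from α,α-diphenylprolinol (10 mol %, enantiomer giving the R adduct), HNTf2 (10 mol %), CH2Cl2, −78 °C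
Reagents that add atoms: none
Why: The acrylate, bound through its carbonyl oxygen to the cationic boron of the oxazaborolidinium ion, should react in a concerted, asynchronous [4+2] cycloaddition in which the nucleophilic diene terminus C2 bonds to the acrylate β-carbon C3 while C5–C4 closes the ring. The closest known reaction type is the oxazaborolidinium-catalysed Diels–Alder reaction of 2-silyloxybuta-1,3-dienes with 2,2,2-trifluoroethyl acrylate. Ring A is closed in the intermolecular [4+2] mode, C2–C3 and C4–C5 being formed together and the C1=C10 silyl enol ether being left for the next step. The only new stereocentre, C4, is controlled by the catalyst, whose aryl groups shield one face of the coordinated acrylate. The step needs para regioselectivity (C1–O and C4–C15 in a 1,4-relationship) and enantioselectivity; the first is secured by the silyloxy group, a stronger donor than the C10 methyl group, and the second by the catalyst.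

**Step 3**
Reactants: 4 2,2,2-trifluoroethyl (1R)-3-methyl-4-[tri(propan-2-yl)silyloxy]cyclohex-3-ene-1-carboxylate
Product: 5 2,2,2-trifluoroethyl (1R)-3-methyl-4-oxocyclohex-2-ene-1-carboxylate
Conditions: Pd(OAc)2 (1.05 equiv), MeCN, 40 °C
Reagents that add atoms: none
Why: Saegusa–Ito oxidation of the regiodefined silyl enol ether should give the C10=C5 enone by β-hydride elimination from C5, under neutral conditions that should leave the C4 stereocentre (γ to the enone, α to the ester) untouched.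

**Step 4**
Reactants: 5 2,2,2-trifluoroethyl (1R)-3-methyl-4-oxocyclohex-2-ene-1-carboxylate; 6 vinylmagnesium bromide; 7 3-bromoprop-1-yne
Product: 9 2,2,2-trifluoroethyl (1R,2S,3R)-3-methyl-4-oxo-3-(prop-2-yn-1-yl)-2-vinylcyclohexane-1-carboxylate, via bromomagnesium enolate 8 (not isolated)
Conditions: CH2=CHMgBr, CuBr·SMe2 (10 mol %), THF, −78 °C; then HMPA, propargyl bromide, −78 to −20 °C
Reagents that add atoms: none
Why: Copper-catalysed conjugate addition should deliver the vinyl group to C5 anti to the C4 ester, and the regiospecific enolate should be alkylated at C10 anti to the new C5 substituent (conjugate addition–enolate alkylation), which sets the trans relationship of the future ring-fusion centres and the quaternary C10.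

**Step 5**
Reactants: 9 2,2,2-trifluoroethyl (1R,2S,3R)-3-methyl-4-oxo-3-(prop-2-yn-1-yl)-2-vinylcyclohexane-1-carboxylate
Product: 10 2,2,2-trifluoroethyl (1R,2S,3R,4R)-4-hydroxy-3-methyl-3-(prop-2-yn-1-yl)-2-vinylcyclohexane-1-carboxylate
Conditions: NaBH4, THF/i-PrOH, −20 °C
Reagents that add atoms: none
Why: Borohydride reduction of the only ketone should occur by axial attack on the face opposite the axial C10 methyl group and give the equatorial 1β-alcohol (cis to the methyl group), the low temperature sparing the activated ester.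

**Step 6**
Reactants: 10 2,2,2-trifluoroethyl (1R,2S,3R,4R)-4-hydroxy-3-methyl-3-(prop-2-yn-1-yl)-2-vinylcyclohexane-1-carboxylate
Product: 11 2,2,2-trifluoroethyl (1R,2S,3R,4R)-4-[tert-butyl(dimethyl)silyloxy]-3-methyl-3-(prop-2-yn-1-yl)-2-vinylcyclohexane-1-carboxylate
Conditions: TBSOTf, 2,6-lutidine, CH2Cl2, 0 °C
Reagents that add atoms: tert-butyldimethylsilyl trifluoromethanesulfonate, CC(C)(C)[Si](C)(C)OS(=O)(=O)C(F)(F)F
Why: Silylation with the silyl triflate should protect the hindered C1 hydroxyl, so that it stays distinct from the ring B hydroxyls made later.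

**Step 7**
Reactants: 11 2,2,2-trifluoroethyl (1R,2S,3R,4R)-4-[tert-butyl(dimethyl)silyloxy]-3-methyl-3-(prop-2-yn-1-yl)-2-vinylcyclohexane-1-carboxylate
Product: 12 2,2,2-trifluoroethyl (1R,2S,3R,4R)-4-[tert-butyl(dimethyl)silyloxy]-3-methyl-3-(2-oxopropyl)-2-vinylcyclohexane-1-carboxylate
Conditions: Ph3PAuNTf2 (2 mol %), 1,4-dioxane/H2O, 60 °C
Reagents that add atoms: water, O
Why: Gold-catalysed Markovnikov hydration of the terminal alkyne should give the methyl ketone (C8 carbonyl, C7 methyl) without touching the vinyl group.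

**Step 8**
Reactants: 12 2,2,2-trifluoroethyl (1R,2S,3R,4R)-4-[tert-butyl(dimethyl)silyloxy]-3-methyl-3-(2-oxopropyl)-2-vinylcyclohexane-1-carboxylate
Product: 13 2,2,2-trifluoroethyl (1R,2S,3R,4R)-4-[tert-butyl(dimethyl)silyloxy]-2-formyl-3-methyl-3-(2-oxopropyl)cyclohexane-1-carboxylate
Conditions: O3, CH2Cl2, −78 °C; then PPh3
Reagents that add atoms: ozone, O=[O+][O-]
Why: Ozonolysis with reductive work-up should convert the vinyl group into the C6 aldehyde, the only alkene in the molecule being cleaved.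

**Step 9**
Reactants: 13 2,2,2-trifluoroethyl (1R,2S,3R,4R)-4-[tert-butyl(dimethyl)silyloxy]-2-formyl-3-methyl-3-(2-oxopropyl)cyclohexane-1-carboxylate
Product: 14 1β-[tert-butyl(dimethyl)silyloxy]-8-oxo-11,12,13-trinoreudesm-6-en-15-oic acid (trans-decalin, 5α-H, 10β-methyl, 4α-CO2H)
Conditions: KOH, MeOH/H2O, 0 °C to rt; then 1 M HCl (0 °C) to pH 3
Reagents that add atoms: potassium hydroxide, [K+].[OH-]
Why: Intramolecular aldol condensation of the methyl ketone carbon C7 onto the C6 aldehyde should close ring B as the C8(=O)–C7=C6 enone while hydroxide saponifies the activated ester, the C5 centre staying in the thermodynamically favoured trans ring fusion.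

**Step 10**
Reactants: 14 1β-[tert-butyl(dimethyl)silyloxy]-8-oxo-11,12,13-trinoreudesm-6-en-15-oic acid
Product: 15 1β-[tert-butyl(dimethyl)silyloxy]-7-iodo-8-oxo-11,12,13-trinoreudesm-6-en-15-oic acid
Conditions: I2, pyridine, CH2Cl2, rt
Reagents that add atoms: iodine, II
Why: α-Iodination of the enone by the pyridine addition–iodination–elimination sequence should place iodine at C7 only.

**Step 11**
Reactants: 15 1β-[tert-butyl(dimethyl)silyloxy]-7-iodo-8-oxo-11,12,13-trinoreudesm-6-en-15-oic acid; 16 4,4,5,5-tetramethyl-2-(prop-1-en-2-yl)-1,3,2-dioxaborolane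
Product: 17 1β-[tert-butyl(dimethyl)silyloxy]-8-oxoeudesma-6,11-dien-15-oic acid
Conditions: Pd(dppf)Cl2 (5 mol %), K3PO4, dioxane/H2O, 50 °C
Reagents that add atoms: none
Why: Suzuki–Miyaura coupling of the α-iodoenone should attach the isopropenyl group (C11–C13) to C7 as a robust precursor of the acrylic acid.

**Step 12**
Reactants: 17 1β-[tert-butyl(dimethyl)silyloxy]-8-oxoeudesma-6,11-dien-15-oic acid
Product: 18 1β-[tert-butyl(dimethyl)silyloxy]-6α,7α-epoxy-8-oxoeudesm-11-en-15-oic acid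
Conditions: H2O2 (30% aq), NaOH, MeOH, 0 °C; then aq NaH2PO4
Reagents that add atoms: hydrogen peroxide, OO
Why: Weitz–Scheffer nucleophilic epoxidation should attack the enone β-carbon C6 from the α-face, anti to the axial C10 methyl group that is 1,3-diaxial to the β-trajectory, which sets the 6α-oxygen; the electron-rich isopropenyl alkene should not react.

**Step 13**
Reactants: 18 1β-[tert-butyl(dimethyl)silyloxy]-6α,7α-epoxy-8-oxoeudesm-11-en-15-oic acid
Product: 20 1β-[tert-butyl(dimethyl)silyloxy]-8α-hydroxyeudesm-11-en-15,6α-olide, via dihydroxy acid 19 (not isolated)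
Conditions: Li, NH3(l), THF, EtOH, −78 to −33 °C; NH4Cl; then EDC·HCl, DMAP (cat.), CH2Cl2, rt
Reagents that add atoms: none
Why: Dissolving-metal reduction should cleave the C7–O bond of the epoxy ketone, protonate the enolate at C7 from the axial α-face (isopropenyl equatorial, β) and reduce the ketone to the thermodynamically favoured equatorial 8α-alcohol, after which carbodiimide lactonisation can involve only the 6α-hydroxyl, which lies peri to the equatorial C4 carboxyl, and so distinguishes C6–OH from C8–OH.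

**Step 14**
Reactants: 20 1β-[tert-butyl(dimethyl)silyloxy]-8α-hydroxyeudesm-11-en-15,6α-olide
Product: 22 1β-[tert-butyl(dimethyl)silyloxy]-15-methoxy-6α,15-epoxyeudesm-11-en-8α-ol (mixture of C15 anomers), via lactol 21 (not isolated)
Conditions: i-Bu2AlH, CH2Cl2, −78 °C; Rochelle salt; then MeOH, PPTS, rt
Reagents that add atoms: methanol, CO
Why: Partial reduction of the γ-lactone to the lactol followed by Fischer-type acetalisation should give the cyclic methyl acetal, which masks the C15 aldehyde and the 6α-hydroxyl in one group and leaves 8α-OH as the only free hydroxyl; the anomeric centre is lost later.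

**Step 15**
Reactants: 23 methyl 2-(hydroxymethyl)prop-2-enoate
Product: 24 methyl 2-{[tert-butyl(dimethyl)silyloxy]methyl}prop-2-enoate
Conditions: TBSCl, imidazole, CH2Cl2, 0 °C to rt
Reagents that add atoms: tert-butyldimethylsilyl chloride, CC(C)(C)[Si](C)(C)Cl
Why: Standard silylation of the primary allylic alcohol should prevent self-esterification in the later acylation.

**Step 16**
Reactants: 24 methyl 2-{[tert-butyl(dimethyl)silyloxy]methyl}prop-2-enoate
Product: 25 2-{[tert-butyl(dimethyl)silyloxy]methyl}prop-2-enoic acid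
Conditions: LiOH, THF/H2O, 0 °C; then 1 M HCl to pH 3
Reagents that add atoms: lithium hydroxide, [Li+].[OH-]
Why: Saponification of the methyl ester at low temperature should give the acid without conjugate addition to the α-substituted acrylate.

**Step 17**
Reactants: 22 1β-[tert-butyl(dimethyl)silyloxy]-15-methoxy-6α,15-epoxyeudesm-11-en-8α-ol; 25 2-{[tert-butyl(dimethyl)silyloxy]methyl}prop-2-enoic acid
Product: 27 1β-[tert-butyl(dimethyl)silyloxy]-15-methoxy-6α,15-epoxyeudesm-11-en-8α-yl 2-{[tert-butyl(dimethyl)silyloxy]methyl}prop-2-enoate, via mixed anhydride 26 (not isolated)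
Conditions: 2,4,6-trichlorobenzoyl chloride, Et3N, THF, rt; then 22, DMAP, toluene, rt
Reagents that add atoms: none
Why: Yamaguchi esterification should acylate the single free, equatorial 8α-hydroxyl with retention of configuration.

**Step 18**
Reactants: 27 1β-[tert-butyl(dimethyl)silyloxy]-15-methoxy-6α,15-epoxyeudesm-11-en-8α-yl 2-{[tert-butyl(dimethyl)silyloxy]methyl}prop-2-enoate
Product: 29 the corresponding 12-oxoeudesm-11(13)-ene (C7 side chain C(=CH2)CHO), via allylic alcohol 28 (not isolated)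
Conditions: SeO2 (cat.), t-BuOOH (decane), CH2Cl2, rt; then MnO2, CH2Cl2, rt
Reagents that add atoms: tert-butyl hydroperoxide, CC(C)(C)OO
Why: Selenium dioxide allylic oxidation (ene reaction then [2,3]-shift) should oxidise the methyl group of the electron-rich isopropenyl unit while the electron-poor acrylate ester stays inert, and MnO2 should take the allylic alcohol on to the enal.

**Step 19**
Reactants: 29 the 12-oxoeudesm-11(13)-ene
Product: 30 1β-[tert-butyl(dimethyl)silyloxy]-8α-(2-{[tert-butyl(dimethyl)silyloxy]methyl}prop-2-enoyloxy)-15-methoxy-6α,15-epoxyeudesm-11(13)-en-12-oic acid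
Conditions: NaClO2, NaH2PO4, 2-methylbut-2-ene, t-BuOH/H2O, 0 °C to rt
Reagents that add atoms: sodium chlorite, [Na+].[O-]Cl=O
Why: Pinnick oxidation should convert the α-substituted acrolein into the acrylic acid while the C15 aldehyde is still masked as the acetal.

**Step 20**
Reactants: 30 the silyl-protected acetal acid
Product: 31 (1R,4R,5S,6R,7S,8S,10R)-1,6-dihydroxy-8-[2-(hydroxymethyl)prop-2-enoyloxy]-15-oxoeudesm-11(13)-en-12-oic acid (target)
Conditions: HF (48% aq), MeCN, 0 °C to rt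
Reagents that add atoms: water, O
Why: Aqueous hydrofluoric acid should remove both silyl ethers and hydrolyse the mixed methyl acetal, which frees the 6α-hydroxyl and the C15 aldehyde with the formyl group in the thermodynamically favoured equatorial 4α-position.

**Compound list**

1 | 3-methylbut-3-en-2-one | CC(=O)C(C)=C | starting material
2 | 2-methyl-3-[tri(propan-2-yl)silyloxy]buta-1,3-diene | C=C(C)C(=C)O[Si](C(C)C)(C(C)C)C(C)C | intermediate
3 | 2,2,2-trifluoroethyl prop-2-enoate | C=CC(=O)OCC(F)(F)F | starting material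
4 | 2,2,2-trifluoroethyl (1R)-3-methyl-4-[tri(propan-2-yl)silyloxy]cyclohex-3-ene-1-carboxylate | CC1=C(O[Si](C(C)C)(C(C)C)C(C)C)CC[C@H](C1)C(=O)OCC(F)(F)F | intermediate
5 | 2,2,2-trifluoroethyl (1R)-3-methyl-4-oxocyclohex-2-ene-1-carboxylate | O=C1C(C)=C[C@H](C(=O)OCC(F)(F)F)CC1 | intermediate
6 | vinylmagnesium bromide | C=C[Mg]Br | starting material
7 | 3-bromoprop-1-yne | C#CCBr | starting material
8 | bromomagnesium enolate of the C5-vinyl ketone (vinyl trans to the ester) | Br[Mg]OC1=C(C)[C@@H](C=C)[C@H](C(=O)OCC(F)(F)F)CC1 | intermediate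
9 | 2,2,2-trifluoroethyl (1R,2S,3R)-3-methyl-4-oxo-3-(prop-2-yn-1-yl)-2-vinylcyclohexane-1-carboxylate | C#CC[C@]1(C)[C@@H](C=C)[C@H](C(=O)OCC(F)(F)F)CCC1=O | intermediate
10 | 2,2,2-trifluoroethyl (1R,2S,3R,4R)-4-hydroxy-3-methyl-3-(prop-2-yn-1-yl)-2-vinylcyclohexane-1-carboxylate | C#CC[C@]1(C)[C@@H](C=C)[C@H](C(=O)OCC(F)(F)F)CC[C@H]1O | intermediate
11 | 2,2,2-trifluoroethyl (1R,2S,3R,4R)-4-[tert-butyl(dimethyl)silyloxy]-3-methyl-3-(prop-2-yn-1-yl)-2-vinylcyclohexane-1-carboxylate | C#CC[C@]1(C)[C@@H](C=C)[C@H](C(=O)OCC(F)(F)F)CC[C@H]1O[Si](C)(C)C(C)(C)C | intermediate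
12 | 2,2,2-trifluoroethyl (1R,2S,3R,4R)-4-[tert-butyl(dimethyl)silyloxy]-3-methyl-3-(2-oxopropyl)-2-vinylcyclohexane-1-carboxylate | CC(=O)C[C@]1(C)[C@@H](C=C)[C@H](C(=O)OCC(F)(F)F)CC[C@H]1O[Si](C)(C)C(C)(C)C | intermediate
13 | 2,2,2-trifluoroethyl (1R,2S,3R,4R)-4-[tert-butyl(dimethyl)silyloxy]-2-formyl-3-methyl-3-(2-oxopropyl)cyclohexane-1-carboxylate | CC(=O)C[C@]1(C)[C@@H](C=O)[C@H](C(=O)OCC(F)(F)F)CC[C@H]1O[Si](C)(C)C(C)(C)C | intermediate
14 | 1β-[tert-butyl(dimethyl)silyloxy]-8-oxo-11,12,13-trinoreudesm-6-en-15-oic acid (5α-H, 10β-Me, 4α-CO2H) | O=C1C[C@]2(C)[C@@H](C=C1)[C@H](C(=O)O)CC[C@H]2O[Si](C)(C)C(C)(C)C | intermediate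
15 | 1β-[tert-butyl(dimethyl)silyloxy]-7-iodo-8-oxo-11,12,13-trinoreudesm-6-en-15-oic acid | O=C1C[C@]2(C)[C@@H](C=C1I)[C@H](C(=O)O)CC[C@H]2O[Si](C)(C)C(C)(C)C | intermediate
16 | 4,4,5,5-tetramethyl-2-(prop-1-en-2-yl)-1,3,2-dioxaborolane | C=C(C)B1OC(C)(C)C(C)(C)O1 | starting material
17 | 1β-[tert-butyl(dimethyl)silyloxy]-8-oxoeudesma-6,11-dien-15-oic acid | O=C1C[C@]2(C)[C@@H](C=C1C(C)=C)[C@H](C(=O)O)CC[C@H]2O[Si](C)(C)C(C)(C)C | intermediate
18 | 1β-[tert-butyl(dimethyl)silyloxy]-6α,7α-epoxy-8-oxoeudesm-11-en-15-oic acid | O=C1C[C@]2(C)[C@@H]([C@@H](O3)[C@@]31C(C)=C)[C@H](C(=O)O)CC[C@H]2O[Si](C)(C)C(C)(C)C | intermediate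
19 | 1β-[tert-butyl(dimethyl)silyloxy]-6α,8α-dihydroxyeudesm-11-en-15-oic acid (7α-H) | O[C@H]1C[C@]2(C)[C@@H]([C@@H](O)[C@@H]1C(C)=C)[C@H](C(=O)O)CC[C@H]2O[Si](C)(C)C(C)(C)C | intermediate
20 | 1β-[tert-butyl(dimethyl)silyloxy]-8α-hydroxyeudesm-11-en-15,6α-olide | O[C@H]1C[C@]2(C)[C@H]3[C@@H](OC(=O)[C@@H]3CC[C@H]2O[Si](C)(C)C(C)(C)C)[C@@H]1C(C)=C | intermediate
21 | 1β-[tert-butyl(dimethyl)silyloxy]-6α,15-epoxyeudesm-11-ene-8α,15-diol (lactol, C15 anomers) | O[C@H]1C[C@]2(C)[C@H]3[C@@H](OC(O)[C@@H]3CC[C@H]2O[Si](C)(C)C(C)(C)C)[C@@H]1C(C)=C | intermediate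
22 | 1β-[tert-butyl(dimethyl)silyloxy]-15-methoxy-6α,15-epoxyeudesm-11-en-8α-ol (C15 anomers) | O[C@H]1C[C@]2(C)[C@H]3[C@@H](OC(OC)[C@@H]3CC[C@H]2O[Si](C)(C)C(C)(C)C)[C@@H]1C(C)=C | intermediate
23 | methyl 2-(hydroxymethyl)prop-2-enoate | C=C(CO)C(=O)OC | starting material
24 | methyl 2-{[tert-butyl(dimethyl)silyloxy]methyl}prop-2-enoate | C=C(CO[Si](C)(C)C(C)(C)C)C(=O)OC | intermediate
25 | 2-{[tert-butyl(dimethyl)silyloxy]methyl}prop-2-enoic acid | C=C(CO[Si](C)(C)C(C)(C)C)C(=O)O | intermediate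
26 | 2-{[tert-butyl(dimethyl)silyloxy]methyl}prop-2-enoic 2,4,6-trichlorobenzoic anhydride | C=C(CO[Si](C)(C)C(C)(C)C)C(=O)OC(=O)c1c(Cl)cc(Cl)cc1Cl | intermediate
27 | 1β-[tert-butyl(dimethyl)silyloxy]-15-methoxy-6α,15-epoxyeudesm-11-en-8α-yl 2-{[tert-butyl(dimethyl)silyloxy]methyl}prop-2-enoate | C=C(CO[Si](C)(C)C(C)(C)C)C(=O)O[C@H]1C[C@]2(C)[C@H]3[C@@H](OC(OC)[C@@H]3CC[C@H]2O[Si](C)(C)C(C)(C)C)[C@@H]1C(C)=C | intermediate
28 | 12-hydroxy analogue of 27 (C7 side chain C(=CH2)CH2OH) | C=C(CO[Si](C)(C)C(C)(C)C)C(=O)O[C@H]1C[C@]2(C)[C@H]3[C@@H](OC(OC)[C@@H]3CC[C@H]2O[Si](C)(C)C(C)(C)C)[C@@H]1C(CO)=C | intermediate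
29 | 12-oxo analogue of 27 (C7 side chain C(=CH2)CHO) | C=C(CO[Si](C)(C)C(C)(C)C)C(=O)O[C@H]1C[C@]2(C)[C@H]3[C@@H](OC(OC)[C@@H]3CC[C@H]2O[Si](C)(C)C(C)(C)C)[C@@H]1C(C=O)=C | intermediate
30 | 1β-[tert-butyl(dimethyl)silyloxy]-8α-(2-{[tert-butyl(dimethyl)silyloxy]methyl}prop-2-enoyloxy)-15-methoxy-6α,15-epoxyeudesm-11(13)-en-12-oic acid | C=C(CO[Si](C)(C)C(C)(C)C)C(=O)O[C@H]1C[C@]2(C)[C@H]3[C@@H](OC(OC)[C@@H]3CC[C@H]2O[Si](C)(C)C(C)(C)C)[C@@H]1C(=C)C(=O)O | intermediate
31 | (1R,4R,5S,6R,7S,8S,10R)-1,6-dihydroxy-8-[2-(hydroxymethyl)prop-2-enoyloxy]-15-oxoeudesm-11(13)-en-12-oic acid | C=C(CO)C(=O)O[C@H]1C[C@]2(C)[C@@H]([C@@H](O)[C@@H]1C(=C)C(=O)O)[C@H](C=O)CC[C@H]2O | target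

**Step count.** Total: 20 steps. Longest linear sequence: 18 steps (steps 1–14 and 17–20); steps 15 and 16 prepare the side-chain acid.

**Steps most likely to fail**

1. Step 13. Under the dissolving-metal conditions the β,γ-unsaturated ketone formed after epoxide opening may isomerise into conjugation and be over-reduced, or the ketone may be reduced before C7 has reached its equatorial configuration, so that control at C7 and C8 is lost. The fallback sets out from 18 and returns at 20. Single-electron opening of the epoxy ketone with SmI2 (THF/MeOH, −78 °C) should give 1β-[tert-butyl(dimethyl)silyloxy]-6α-hydroxy-8-oxoeudesm-11-en-15-oic acid F1 without touching the ketone. Carbodiimide lactonisation (EDC·HCl, DMAP) should give the keto lactone 1β-[tert-butyl(dimethyl)silyloxy]-8-oxoeudesm-11-en-15,6α-olide F2. An equilibrating Meerwein–Ponndorf–Verley reduction (Al(OiPr)3, i-PrOH, toluene, 60 °C) should then give the more stable equatorial 8α-alcohol 20.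

2. Step 14. The cyclic acetal is trans-fused to both rings, and this strain may divert the acetalisation toward the open-chain dimethyl acetal, so that the distinction between the C6 and C8 hydroxyls is lost. The fallback sets out from 20 and returns at 31; it gives up the cyclic protection and relies on site-selective acylation. Lactol 21 (from 20 with i-Bu2AlH) is converted on purpose with HC(OMe)3, MeOH and camphorsulfonic acid into the open-chain 1β-[tert-butyl(dimethyl)silyloxy]-15,15-dimethoxyeudesm-11-ene-6α,8α-diol F3. Yamaguchi acylation with mixed anhydride 26 should then select the less hindered 8α-hydroxyl, because the 6α-hydroxyl is flanked by the ring-fusion carbon C5, the branched C7 and the peri C4 substituent, and should give the 8α-monoester F4. SeO2/t-BuOOH should give the 12-hydroxy compound F5 and MnO2 the enal F6; Pinnick oxidation should give the acid F7; aqueous HF should remove both silyl groups and hydrolyse the dimethyl acetal to 31.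

3. Step 20. With the free C12 acid present, the acidic medium may cause lactonisation of the liberated 6α-hydroxyl onto C12, or cleavage of the hindered C1 silyl ether may remain incomplete under conditions mild enough to avoid this. The fallback sets out from 30 and returns at 31; it unveils the hydroxyls and the aldehyde while the acid is masked, and frees the acid last under neutral conditions. Alkylation of 30 with allyl bromide and Cs2CO3 in DMF should give the allyl ester F8. Aqueous HF in MeCN should give the allyl ester of the target F9. Deallylation with Pd(PPh3)4 (5 mol %) and PhSiH3 in CH2Cl2 at rt should give 31.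

**Further compounds**

F1 | step 13 | 1β-[tert-butyl(dimethyl)silyloxy]-6α-hydroxy-8-oxoeudesm-11-en-15-oic acid | O=C1C[C@]2(C)[C@@H]([C@@H](O)[C@@H]1C(C)=C)[C@H](C(=O)O)CC[C@H]2O[Si](C)(C)C(C)(C)C
F2 | step 13 | 1β-[tert-butyl(dimethyl)silyloxy]-8-oxoeudesm-11-en-15,6α-olide | O=C1C[C@]2(C)[C@H]3[C@@H](OC(=O)[C@@H]3CC[C@H]2O[Si](C)(C)C(C)(C)C)[C@@H]1C(C)=C
F3 | step 14 | 1β-[tert-butyl(dimethyl)silyloxy]-15,15-dimethoxyeudesm-11-ene-6α,8α-diol | O[C@H]1C[C@]2(C)[C@@H]([C@@H](O)[C@@H]1C(C)=C)[C@H](C(OC)OC)CC[C@H]2O[Si](C)(C)C(C)(C)C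
F4 | step 14 | 1β-[tert-butyl(dimethyl)silyloxy]-6α-hydroxy-15,15-dimethoxyeudesm-11-en-8α-yl 2-{[tert-butyl(dimethyl)silyloxy]methyl}prop-2-enoate | C=C(CO[Si](C)(C)C(C)(C)C)C(=O)O[C@H]1C[C@]2(C)[C@@H]([C@@H](O)[C@@H]1C(C)=C)[C@H](C(OC)OC)CC[C@H]2O[Si](C)(C)C(C)(C)C
F5 | step 14 | 12-hydroxy analogue of F4 (C7 side chain C(=CH2)CH2OH) | C=C(CO[Si](C)(C)C(C)(C)C)C(=O)O[C@H]1C[C@]2(C)[C@@H]([C@@H](O)[C@@H]1C(CO)=C)[C@H](C(OC)OC)CC[C@H]2O[Si](C)(C)C(C)(C)C
F6 | step 14 | 12-oxo analogue of F4 (C7 side chain C(=CH2)CHO) | C=C(CO[Si](C)(C)C(C)(C)C)C(=O)O[C@H]1C[C@]2(C)[C@@H]([C@@H](O)[C@@H]1C(C=O)=C)[C@H](C(OC)OC)CC[C@H]2O[Si](C)(C)C(C)(C)C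
F7 | step 14 | 1β-[tert-butyl(dimethyl)silyloxy]-8α-(2-{[tert-butyl(dimethyl)silyloxy]methyl}prop-2-enoyloxy)-6α-hydroxy-15,15-dimethoxyeudesm-11(13)-en-12-oic acid | C=C(CO[Si](C)(C)C(C)(C)C)C(=O)O[C@H]1C[C@]2(C)[C@@H]([C@@H](O)[C@@H]1C(=C)C(=O)O)[C@H](C(OC)OC)CC[C@H]2O[Si](C)(C)C(C)(C)C
F8 | step 20 | allyl ester of 30 | C=C(CO[Si](C)(C)C(C)(C)C)C(=O)O[C@H]1C[C@]2(C)[C@H]3[C@@H](OC(OC)[C@@H]3CC[C@H]2O[Si](C)(C)C(C)(C)C)[C@@H]1C(=C)C(=O)OCC=C
F9 | step 20 | allyl ester of 31 | C=C(CO)C(=O)O[C@H]1C[C@]2(C)[C@@H]([C@@H](O)[C@@H]1C(=C)C(=O)OCC=C)[C@H](C=O)CC[C@H]2O
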